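At 8.0 d you will read gamma, a flask you have followed up to 5.00 d, and the question to put to its readings is how much product each catalyst makes before it stops working.

in all of them: substrate 1.5 M; free catalyst 0.2 mol%
- gamma: reagent 1.1 equiv; capture agent 0.030 M; temperature 20 °C; the very flask that is asked about, followed so far
- epsilon: reagent 1.1 equiv; capture agent 0.030 M; temperature 15 °C; run made earlier
- flask: reagent 1.10 equiv; capture agent 0.0300 M; temperature 20 °C; time 8.0 d

- gamma (time / d: product / %, substrate / %): 0.417: 2.6, 97.1; 1.25: 8.0, 92.2; 2.00: 9.6, 92.1; 3.00: 9.0, 89.0; 5.00: 9.8, 87.0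
- epsilon (time / d: product / %, substrate / %): 0.417: 1.6, 97.3; 1.25: 3.7, 96.9; 2.00: 5.0, 92.0; 3.00: 8.3, 93.4; 5.00: 8.1, 92.8

(scatter of a reading: 1 percentage point)

- the volume of additions can be left aside
- a reading or a percentage of product counts all its forms, free or not

- dusk: change nothing and wait 4.0 d more
- winter: at 8.0 d add free catalyst, 50.0% of the amount charged, then wait 4.0 d
- spring: at 8.0 d raise the temperature by 15 K, then wait 4.0 d

- product, in percent of the substrate first charged, at 8.0 d
- what to do for the largest gain in product; "none" if nothing gains more than 2 percentage points (dusk / winter / spring / none)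
- product present, in percent of the substrate first charged, after dusk
- product present, in percent of the substrate first charged, after spring

Read the two tables column against column. At 1.25 d gamma, at 20 °C, holds 8.0% of product and epsilon, at 15 °C, holds 3.7%, so gamma has twice as much; but at 5.00 d they read 9.8% and 8.1%, a ratio of 1.21, with a scatter of 1 percentage point on each reading. Somewhere between those rows, then, control changes hands: I read the early rows as a matter of rate, and the late ones as a matter of how much the catalyst can give.

Now read down gamma. Product reads 9.6%, 9.0% and 9.8% from 2.00 d on, while substrate still reads 87.0%, so the stop in gamma is not a lack of substrate. The capture agent, however, is charged at ten times the catalyst, so, taken one for one, it could hold the whole catalyst charge and keep 90.0% of its own charge to spare.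

My reckoning therefore rests on one number, the turnover number, the product made per catalyst charged before that catalyst is lost. 49.0 is what the last reading of gamma gives. On the charged loading that means 9.80% at 8.0 d. Dusk and spring bring no new catalyst, so I leave both there, but winter's added catalyst should bring 4.9 points, more than the margin of 2 points.

The forecast, a little above me on spring, gives 9.9% at 8.0 d, 10% after dusk and 10.5% after spring, and chooses winter, holding that “the catalyst is used up or poisoned”.

    substrate + free catalyst ⇌ catalyst intermediate A (K = 0.0770 M⁻¹, k = 8.70 M⁻¹ h⁻¹, Ea = 53.0 kJ mol⁻¹, ΔH = −24.0 kJ mol⁻¹)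
    reagent + catalyst intermediate A ⇌ catalyst intermediate B (K = 0.430 M⁻¹, k = 69.0 M⁻¹ h⁻¹, Ea = 52.0 kJ mol⁻¹, ΔH = 19.0 kJ mol⁻¹)
    catalyst intermediate B ⇌ free catalyst + product (K = 96.0 M, k = 29.0 h⁻¹, Ea = 71.0 kJ mol⁻¹, ΔH = −32.0 kJ mol⁻¹)
    crystals ⇌ product, rate k4*(cs4 - [product]) while solid is left; crystals form when [product] > cs4 (solubility = 0.550 M, k = 0.270 h⁻¹)
    catalyst intermediate A + capture agent → trapped intermediate (k = 8.50 M⁻¹ h⁻¹, Ea = 56.0 kJ mol⁻¹)
    (constants at 20 °C)

The flask gives 12.9% at 8.0 d, 13.2% after dusk and 13.5% after spring, and winter is the best choice, with a gain of 5.4 points; my 9.80% lies lower than the flask, whose product at 8.0 d comes to 64.6 per catalyst charged. In the flask at 8.00 d, 97.3% of the catalyst charged stands as trapped intermediate and 2.35% as free catalyst, with 90% of the capture agent left. Put the turnover number of 49.0 on the neighbouring flask with 0.34 mol% of free catalyst and it gives 16.7%; that flask holds 21.2% at 8.0 d.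

The numbers in the tables were generated by integration on assumed constants, and the scatter is random.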